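**Plan**

1. Locants (target numbering): ring A = 5′,6′-dimethyl-2′-pyranone (O1′, C2′=O, C3′, C4′–O); ring B = C3′–C4′–O–C4a–C10a–C11; ring C (seven-membered) = C4a (hemiketal), C5 (CHOH), C6 (C=O), C6a (C–OH), C9a, C10 (CHMe), C10a; ring D = C6a, C7 (CMe2), C8 (C=O), C9, C9a.
2. Retrosynthetic cuts, in order: C4a–OH/C5–OH (epoxidation–hydration of a C4a=C5 enol ether); O4′–C4a (cyclodehydration onto a C4a,C6-diketone); C6=O (β-oxidation of a C4a enone); C11–C3′ (reductive alkylation of the pyranone by a C11 lactol); then ring C at C6–C6a and C4a–C10a in one (4+3) event.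
3. Enabling feature: in ring C the four-carbon unit C6a–C9a–C10–C10a carries the C6a oxygen and the C11 carbon on the same face. Tying O(C6a) to C11 as a lactone turns this unit into a 2-pyranone fused to ring D, an s-cis-locked diene. The three-carbon unit C4a–C5–C6, with C4a at the ketone level, is the vinylcarbene of a cyclopropenone ketal.
4. Forward order: ring D (commercial dione) → 2-pyranone as temporary ring → ring C by (4+3) cycloaddition → lactone bridge reduced and ring A joined at C11 → C6 oxidized and ring B closed → ring D enone → C5/C4a oxygenation last.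
5. Stereochemistry: a CBS-derived C8 carbinol (later oxidized) steers the cycloaddition face and so sets C6a; the lactone bridge fixes C10a cis to the C6a oxygen; C10 is set by thermodynamic protonation (methyl trans to C11); C5 and C4a arise by anti opening of an epoxy acetal followed by equilibration.

Key step: step 6

Assumption: the hemiketal carbon C4a and the α-ketol carbon C5 are configurationally labile (ring-chain tautomerism, enolization of the open 2-hydroxy-1,3-diketone), and their natural configuration is taken to be the thermodynamically preferred one.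

**Route**

Step 1
Reactants: 1 2,2-dimethylcyclopentane-1,3-dione
Product: 2 (3S)-3-hydroxy-2,2-dimethylcyclopentan-1-one
Conditions: (R)-1-methyl-3,3-diphenyltetrahydro-1H,3H-pyrrolo[1,2-c][1,3,2]oxazaborole ((R)-Me-CBS, 0.1 equiv), BH3·SMe2 (0.6 equiv), THF, −30 °C; MeOH, then aq. work-up
Reagents that add atoms: none
Why: Corey–Bakshi–Shibata reduction differentiates the two enantiotopic carbonyl faces, the (R)-catalyst binding the ketone with the quaternary C2 as the large group so that hydride delivery should give the 3S carbinol, while sub-stoichiometric borane limits diol formation.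

Step 2
Reactants: 2 (3S)-3-hydroxy-2,2-dimethylcyclopentan-1-one
Product: 3 (3S)-3-[(tert-butyldimethylsilyl)oxy]-2,2-dimethylcyclopentan-1-one
Conditions: TBSOTf (1.3 equiv), 2,6-lutidine (2 equiv), CH2Cl2, 0 °C
Reagents that add atoms: tert-butyldimethylsilyl trifluoromethanesulfonate, CC(C)(C)[Si](C)(C)OS(=O)(=O)C(F)(F)F
Why: O-silylation with the silyl triflate protects the hindered neopentyl alcohol without touching the ketone or the stereocentre.

Step 3
Reactants: 3 (3S)-3-[(tert-butyldimethylsilyl)oxy]-2,2-dimethylcyclopentan-1-one; 4 ethyl but-2-ynoate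
Product: 5 (6S)-6-[(tert-butyldimethylsilyl)oxy]-4,7,7-trimethyl-6,7-dihydrocyclopenta[b]pyran-2(5H)-one
Conditions: KN(SiMe3)2 (1.1 equiv), THF, −78 °C; 4 (1.2 equiv), −78 → 23 °C; aq. NH4Cl
Reagents that add atoms: none
Why: Base-mediated annulation of a ketone enolate with an alkynoate (Michael addition at the β-carbon of 4, proton shift to the extended enolate, O-acylative ring closure with loss of ethoxide) gives the 2-pyranone, and since 3 can enolize only toward its CH2 the ring fusion is regiodefined.

Step 4
Reactants: 6 1-bromo-3-chloro-2,2-dimethoxypropane; 7 propane-1,3-diol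
Product: 8 2-(bromomethyl)-2-(chloromethyl)-1,3-dioxane
Conditions: 7 (1.1 equiv), H2SO4 (cat.), 140 °C, distillation of MeOH
Reagents that add atoms: none
Why: Acid-catalysed transketalization, driven by removal of methanol, exchanges the dimethyl ketal for the 1,3-dioxane and leaves both halomethyl groups intact.

Step 5
Reactants: 8 2-(bromomethyl)-2-(chloromethyl)-1,3-dioxane
Product: 9 cyclopropenone 1,3-propanediyl ketal
Conditions: KNH2 (3 equiv), NH3 (l), −50 °C; NH4Cl; pentane extraction, cold storage
Reagents that add atoms: none
Why: Double dehydrohalogenation (1,3-elimination to the halocyclopropane, then 1,2-elimination) is the standard entry to cyclopropenone ketals, and the product is kept cold because it ring-opens near 70 °C.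

Step 6
Reactants: 5 (6S)-6-[(tert-butyldimethylsilyl)oxy]-4,7,7-trimethyl-6,7-dihydrocyclopenta[b]pyran-2(5H)-one; 9 cyclopropenone 1,3-propanediyl ketal
Product: 11 lactone-bridged (4+3) adduct, via vinylcarbene 10 (not isolated)
Conditions: 9 (3 equiv), benzene, 75 °C, sealed tube, 24 h
Reagents that add atoms: none
Why: At 75 °C 9 opens reversibly to the π-delocalized singlet vinylcarbene 10, whose nucleophilic carbene carbon adds to the electrophilic C7a (δ-position, pyranone numbering) and whose electrophilic dialkoxy carbon adds to the nucleophilic C3 (α-position), so that C6–C6a and C4a–C10a form in one operation and C4a arrives as a ketal. The closest known reaction type is the thermal (4+3) cycloaddition of cyclopropenone ketals with 2-pyranones used for tropone annulation, the difference being that the lactone bridge is kept instead of being lost as CO2. Ring C is closed by a suprafacial (4+3) cycloaddition across the s-cis-locked pyranone diene, which leaves the former ring oxygen and C2 as a lactone bridge in a bicyclo[3.2.2]nonadiene. C6a and C10a are bridgeheads, so the bridge fixes their relative configuration (C6a–O and C10a–C11 cis on ring C), and the absolute sense should follow from addition to the pyranone face anti to the C6 silyloxy group, any minor diastereomer being removed by chromatography. The step needs regioselectivity (secured by the polarity match and by sterics, the small CH terminus going to the hindered C7a and the bulky ketal terminus to C3–H), preference for (4+3) over the cyclopropene Diels–Alder mode (secured by working at the temperature where the carbene forms) and survival of the bridge (temperature held at 75 °C and short heating to avoid CO2 extrusion).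

Step 7
Reactants: 11 lactone-bridged (4+3) adduct
Product: 12 bridged C11 lactol
Conditions: i-Bu2AlH (1.2 equiv), CH2Cl2, −78 °C; aq. potassium sodium tartrate
Reagents that add atoms: none
Why: Partial reduction of the lactone with i-Bu2AlH at −78 °C should stop at the tetrahedral aluminate and give the lactol (anomer mixture, of no consequence), the ketal, silyl ether and both alkenes being inert.

Step 8
Reactants: 13 ethyl 3-oxopentanoate; 14 N-methoxy-N-methylacetamide
Product: 16 4-hydroxy-5,6-dimethyl-2H-pyran-2-one, via diketo ester 15 (not isolated)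
Conditions: LiN(i-Pr)2 (3.0 equiv), THF, −78 → 0 °C; 14, −78 → 0 °C; aq. HCl; then DBU, PhMe, 110 °C
Reagents that add atoms: none
Why: γ-Acylation of the β-keto ester dianion by the Weinreb amide gives the 3,5-diketo ester, which lactonizes through its terminal enol under amidine base to the 4-hydroxy-2-pyranone (classical triketide cyclization) with no stereocentre involved.

Step 9
Reactants: 12 bridged C11 lactol; 16 4-hydroxy-5,6-dimethyl-2H-pyran-2-one
Product: 17 C11-linked hydroxypyranone ketal
Conditions: 16 (1.2 equiv), Hantzsch ester (diethyl 2,6-dimethyl-1,4-dihydropyridine-3,5-dicarboxylate, 1.3 equiv), EtOH, 40 °C, no amine catalyst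
Reagents that add atoms: none
Why: Three-component reductive alkylation (Knoevenagel condensation of the acidic pyranone with the latent aldehyde of the lactol, then 1,4-hydride transfer from the Hantzsch ester to the alkylidene) forms C11–C3′ and frees the C6a hydroxyl, and C10a should keep its configuration because it stays a non-enolizable bridgehead in the lactol and no amine is present to form a dienamine.

Step 10
Reactants: 17 C11-linked hydroxypyranone ketal
Product: 18 C4a enone diol
Conditions: aq. HF (48%), MeCN, 0 → 23 °C
Reagents that add atoms: water, O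
Why: Aqueous HF hydrolyses the allylic ketal to the C4a enone and cleaves the silyl ether in one operation (acetal hydrolysis and fluoride desilylation), under conditions mild enough for the tertiary C6a alcohol and the C10a stereocentre.

Step 11
Reactants: 18 C4a enone diol
Product: 20 ring-B vinylogous ester 8-ol, via β-diketone 19 (not isolated)
Conditions: Na2PdCl4 (0.2 equiv), t-BuOOH (1.5 equiv), AcOH–H2O, 50 °C; then TsOH·H2O (cat.), PhMe, 4 Å sieves, 60 °C
Reagents that add atoms: tert-butyl hydroperoxide, CC(C)(C)OO
Why: Wacker–Tsuji oxidation of the enone (oxypalladation at the β-carbon C6 by the hydroperoxide) should give the cyclic β-diketone, and acid then condenses the pyranone hydroxyl with the C4a carbonyl and dehydrates toward C5, the only conjugating direction, closing ring B as a vinylogous ester without enolization at C10a.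

Step 12
Reactants: 20 ring-B vinylogous ester 8-ol
Product: 22 enol ether bis-enone, via deconjugated 8-ketone 21 (not isolated)
Conditions: Dess–Martin periodinane (1.5 equiv), CH2Cl2, 0 → 23 °C; then Et3N (3 equiv), 23 °C
Reagents that add atoms: none
Why: Dess–Martin oxidation of the only secondary alcohol gives the β,γ-unsaturated C8 ketone, which the amine isomerizes to the conjugated cyclopentenone, and because protonation at C10 is reversible through the dienolate the methyl group should settle trans to C11 (both pseudo-equatorial on ring C), the natural C10 configuration.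

Step 13
Reactants: 22 enol ether bis-enone
Product: 24 CNP0525404.1 (target), via epoxy acetal 23 (not isolated)
Conditions: dimethyldioxirane (1.1 equiv, acetone), −40 → 0 °C; then THF–H2O (NaH2PO4/Na2HPO4 buffer, pH 6), 23 °C
Reagents that add atoms: dimethyldioxirane, CC1(C)OO1; water, O
Why: In a Rubottom-type oxidation dimethyldioxirane epoxidizes the electron-rich C4a=C5 enol ether (both enones and the pyranone are electron-poor) and water opens the epoxy acetal at C4a anti to the C5 oxygen to give the trans 4a,5-diol, after which both centres can equilibrate through hemiketal ring opening and enolization of C5 to the trans-fused, anomerically stabilized natural arrangement.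

**Compound list**

1 | 2,2-dimethylcyclopentane-1,3-dione | CC1(C)C(=O)CCC1=O | starting material
2 | (3S)-3-hydroxy-2,2-dimethylcyclopentan-1-one | O=C1CC[C@H](O)C1(C)C | intermediate
3 | (3S)-3-[(tert-butyldimethylsilyl)oxy]-2,2-dimethylcyclopentan-1-one | O=C1CC[C@H](O[Si](C)(C)C(C)(C)C)C1(C)C | intermediate
4 | ethyl but-2-ynoate | CC#CC(=O)OCC | starting material
5 | (6S)-6-[(tert-butyldimethylsilyl)oxy]-4,7,7-trimethyl-6,7-dihydrocyclopenta[b]pyran-2(5H)-one | Cc1cc(=O)oc2c1C[C@H](O[Si](C)(C)C(C)(C)C)C2(C)C | intermediate
6 | 1-bromo-3-chloro-2,2-dimethoxypropane | COC(CBr)(CCl)OC | starting material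
7 | propane-1,3-diol | OCCCO | starting material
8 | 2-(bromomethyl)-2-(chloromethyl)-1,3-dioxane | ClCC1(CBr)OCCCO1 | intermediate
9 | cyclopropenone 1,3-propanediyl ketal (4,8-dioxaspiro[2.5]oct-1-ene) | C1=CC12OCCCO2 | intermediate
10 | vinylcarbene from ring opening of 9, drawn as the zwitterion 2-(1,3-dioxan-2-ylium-2-yl)ethen-1-ide | [CH-]=CC1=[O+]CCCO1 | intermediate (not isolated)
11 | lactone-bridged (4+3) adduct: ring C with C4a 1,3-dioxane ketal, C5=C6 and C9a=C10; lactone bridge O(C6a)–C11(=O)–C10a on one face of ring C; (8S)-OTBS cis to the lactone oxygen on ring D; C7 gem-dimethyl | O1CCCOC12C=C[C@@]3(OC(=O)[C@@H]24)C(=C4C)C[C@H](O[Si](C)(C)C(C)(C)C)C3(C)C | intermediate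
12 | bridged C11 lactol (11 with C11 as CH–OH, anomer mixture) | O1CCCOC12C=C[C@@]3(OC(O)[C@@H]24)C(=C4C)C[C@H](O[Si](C)(C)C(C)(C)C)C3(C)C | intermediate
13 | ethyl 3-oxopentanoate | CCC(=O)CC(=O)OCC | starting material
14 | N-methoxy-N-methylacetamide | CC(=O)N(C)OC | starting material
15 | ethyl 4-methyl-3,5-dioxohexanoate | CC(=O)C(C)C(=O)CC(=O)OCC | intermediate (not isolated)
16 | 4-hydroxy-5,6-dimethyl-2H-pyran-2-one | Cc1oc(=O)cc(O)c1C | intermediate
17 | C11-linked hydroxypyranone ketal: C10a–C11H2–C3′ of the 4′-hydroxypyranone; free C6a–OH cis to C11; C4a 1,3-dioxane ketal; C5=C6; C9a=C10; (8S)-OTBS | Cc1oc(=O)c(c(O)c1C)C[C@@H]2C(C)=C3C[C@H](O[Si](C)(C)C(C)(C)C)C(C)(C)[C@@]3(O)C=CC24OCCCO4 | intermediate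
18 | C4a enone diol: C4a ketone conjugated to C5=C6; C6a–OH; (8S)-OH; C9a=C10; free 4′-hydroxypyranone | Cc1oc(=O)c(c(O)c1C)C[C@@H]2C(C)=C3C[C@H](O)C(C)(C)[C@@]3(O)C=CC2=O | intermediate
19 | β-diketone: C4a and C6 ketones, C5 H2; otherwise as 18 | Cc1oc(=O)c(c(O)c1C)C[C@@H]2C(C)=C3C[C@H](O)C(C)(C)[C@@]3(O)C(=O)CC2=O | intermediate (not isolated)
20 | ring-B vinylogous ester 8-ol: O4′–C4a=C5–C6(=O); C6a–OH; (8S)-OH; C9a=C10 | Cc1oc(=O)c2c(c1C)OC1=CC(=O)[C@@]3(O)C(C[C@H](O)C3(C)C)=C(C)[C@H]1C2 | intermediate
21 | deconjugated 8-ketone: as 20 with C8=O, C9 H2, C9a=C10 | Cc1oc(=O)c2c(c1C)OC1=CC(=O)[C@@]3(O)C(CC(=O)C3(C)C)=C(C)[C@H]1C2 | intermediate (not isolated)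
22 | enol ether bis-enone: O4′–C4a=C5–C6(=O); C8(=O)–C9=C9a; C10 methyl trans to C11; C6a–OH | Cc1oc(=O)c2c(c1C)OC1=CC(=O)[C@@]3(O)C(=CC(=O)C3(C)C)[C@H](C)[C@H]1C2 | intermediate
23 | 4a,5-epoxy acetal of 22 (epoxide oxygen on the ring C face opposite the C6a hydroxyl) | Cc1oc(=O)c2c(c1C)O[C@]14O[C@@H]4C(=O)[C@@]3(O)C(=CC(=O)C3(C)C)[C@H](C)[C@H]1C2 | intermediate (not isolated)
24 | CNP0525404.1, (4aS,5R,6aR,10R,10aR) in the numbering above | Cc1oc(=O)c2c(c1C)O[C@]1(O)[C@H](O)C(=O)[C@@]3(O)C(=CC(=O)C3(C)C)[C@H](C)[C@H]1C2 | target

**Step count and risks**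

Total step count: 13. Longest linear sequence: 10 steps (steps 1, 2, 3, 6, 7, 9, 10, 11, 12, 13).

Steps most likely to fail:

Step 6. What may go wrong: slow cycloaddition at the hindered C7a, loss of CO2 from the adduct on prolonged heating, and poor facial selectivity because the directing silyloxy group is remote from the reacting carbons. The fallback moves the stereochemical decision from substrate control in the cycloaddition to reagent control afterwards. It sets out from 1, which is annulated with 4 as in step 3 to give 4,7,7-trimethyl-5H-cyclopenta[b]pyran-2,6(7H)-dione F1. Heating F1 with 9 at 75 °C should give the racemic 8-oxo adduct F2. Reduction with (R)-Me-CBS and catecholborane should convert both enantiomers into 8S carbinols, which are diastereomers and separable by chromatography. The one with the hydroxyl cis to the lactone oxygen, the 8S-hydroxy adduct F3, is silylated (TBSOTf, 2,6-lutidine) and the fallback comes back to the route at 11.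

Step 11. What may go wrong: sluggish oxypalladation at the neopentyl β-carbon C6, oxidative degradation of the free hydroxypyranone, or epimerization at C10a during prolonged heating in acid. The fallback sets out from 18 and replaces the one-step oxidation by two steps. Weitz–Scheffer epoxidation (t-BuOOH, DBU, CH2Cl2) should give the 5,6-epoxy ketone F4. Isomerization with Pd(PPh3)4 and dppe in toluene at 80 °C (zerovalent palladium opens the Cα–O bond, then β-hydride elimination) should give the β-diketone, and the fallback comes back to the route at 19, which is closed to 20 with acid as in step 11.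

Step 13. What may go wrong: epoxidation from the face that leads to the C5 epimer with incomplete equilibration afterwards, capture of the C4a oxocarbenium by the C6a hydroxyl instead of water, or over-oxidation. The fallback sets out from 22 and sets C5 by hydride delivery instead of oxygen delivery. The crude hydration product, in which 5-epi-24 F5 may predominate, is oxidized with Dess–Martin periodinane to the 5-oxo hemiketal F6. Its C5 carbonyl, flanked by the hemiketal carbon and the C6 ketone, should be the most electrophilic one. Saksena–Evans reduction with Me4NBH(OAc)3 in AcOH–MeCN at −20 °C should deliver hydride from the borate bound to the cis C4a and C6a hydroxyls, placing the C5 hydroxyl on the opposite face, and the fallback comes back to the route at 24.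

**Further compounds**

F1 | step 6 | 4,7,7-trimethyl-5H-cyclopenta[b]pyran-2,6(7H)-dione | Cc1cc(=O)oc2c1CC(=O)C2(C)C
F2 | step 6 | racemic 8-oxo adduct (8-ketone analogue of 11, one enantiomer drawn) | O1CCCOC12C=C[C@@]3(OC(=O)[C@@H]24)C(=C4C)CC(=O)C3(C)C
F3 | step 6 | 8S-hydroxy adduct (desilyl 11) | O1CCCOC12C=C[C@@]3(OC(=O)[C@@H]24)C(=C4C)C[C@H](O)C3(C)C
F4 | step 11 | 5,6-epoxy ketone of 18 (epoxide configuration not defined) | Cc1oc(=O)c(c(O)c1C)C[C@@H]2C(C)=C3C[C@H](O)C(C)(C)[C@@]3(O)C4OC4C2=O
F5 | step 13 | 5-epi-24 | Cc1oc(=O)c2c(c1C)O[C@]1(O)[C@@H](O)C(=O)[C@@]3(O)C(=CC(=O)C3(C)C)[C@H](C)[C@H]1C2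
F6 | step 13 | 5-oxo hemiketal (C5 ketone analogue of 24) | Cc1oc(=O)c2c(c1C)O[C@]1(O)C(=O)C(=O)[C@@]3(O)C(=CC(=O)C3(C)C)[C@H](C)[C@H]1C2
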